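**Plan**

- Retrosynthesis: the C6 phenol is masked as a benzyl ether. The C4–C4a bond of ring C is cut to an aryl anion at C4a and a Weinreb amide at C4. The C2–O1 bond is then cut to an aryloxide and a cinnamyl electrophile.
- Enabling feature: once C4–C4a is gone, ring A is a 4-oxygenated 3,5-dimethoxyphenyl ether with a local mirror plane through C8a and C6, so C4a and C8 are one and the same position. A single bromine can only land there, and the adjacent C5-OMe, C6-O and C7-OMe groups are already in place.
- Forward: ring A (bromophenol from syringaldehyde, three steps) and ring B (cinnamyl carbonate from 3,4-dimethoxycinnamic acid, two steps) are joined at C2–O1. The remaining vinyl group is raised to the Weinreb amide, and ring C is closed last.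
- Stereochemistry: the only centre, C2 (S), is set under ligand control in an iridium-catalysed branched-selective allylic etherification and is a spectator from then on.
- The C4 ketone, which opens the retro-oxa-Michael racemisation channel, first appears at the cold quench of the ring closure, and only a neutral hydrogenolysis follows.

Key step: step 10

Assumption: the (Sa,Sc,Sc) enantiomer of ligand L, N,N-bis(1-phenylethyl)dinaphtho[2,1-d:1',2'-f][1,3,2]dioxaphosphepin-4-amine, is taken to steer the aryloxide to the face that gives (S)-11; both antipodes are commercial, so the mirror-image ligand is used should the first batch of 11 prove to be (R).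

**Route**

Step 1
Reactants: 1 syringaldehyde
Product: 2 4-(benzyloxy)-3,5-dimethoxybenzaldehyde
Conditions: BnBr, K2CO3, DMF, 60 °C
Reagents that add atoms: benzyl bromide, BrCc1ccccc1
Why: Williamson etherification of the only acidic OH masks the future C6 phenol as a benzyl ether that should tolerate peracid, borane, oxoammonium and organolithium reagents and can be removed at the end under neutral conditions.

Step 2
Reactants: 2 4-(benzyloxy)-3,5-dimethoxybenzaldehyde
Product: 3 4-(benzyloxy)-2-bromo-3,5-dimethoxybenzaldehyde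
Conditions: NBS, MeCN, 0 °C to rt, dark
Reagents that add atoms: N-bromosuccinimide, O=C1CCC(=O)N1Br
Why: Electrophilic aromatic bromination can give only one monobromide because the two open ring positions are related by the mirror plane through C1 and C4, while the formyl group and the first bromine slow a second substitution and the dark, polar medium suppresses radical attack on the benzyl CH2.

Step 3
Reactants: 3 4-(benzyloxy)-2-bromo-3,5-dimethoxybenzaldehyde
Product: 5 4-(benzyloxy)-2-bromo-3,5-dimethoxyphenol, via aryl formate 4 (not isolated)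
Conditions: mCPBA, CH2Cl2, 0 °C to rt; NaHCO3 wash; crude 4, K2CO3 (0.2 equiv), MeOH, 0 °C, Ar
Reagents that add atoms: m-chloroperoxybenzoic acid, O=C(OO)c1cccc(Cl)c1
Why: Baeyer–Villiger oxidation of an electron-rich benzaldehyde proceeds with aryl migration (Dakin-type outcome), and mild methanolysis of the formate should free the phenol without touching the aryl bromide or the benzyl ether.

Step 4
Reactants: 6 (E)-3,4-dimethoxycinnamic acid
Product: 8 (E)-3-(3,4-dimethoxyphenyl)prop-2-en-1-ol, via mixed carbonic anhydride 7 (not isolated)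
Conditions: ClCO2Et, Et3N, THF, −10 °C; filter; NaBH4, THF/H2O, 0 °C
Reagents that add atoms: ethyl chloroformate, CCOC(=O)Cl (atoms kept in 7 only)
Why: Activation as the mixed carbonic anhydride followed by borohydride reduction is a standard 1,2-selective passage from cinnamic acids to (E)-cinnamyl alcohols with retention of the alkene geometry.

Step 5
Reactants: 8 (E)-3-(3,4-dimethoxyphenyl)prop-2-en-1-ol
Product: 9 (E)-3-(3,4-dimethoxyphenyl)allyl methyl carbonate
Conditions: ClCO2Me, pyridine, CH2Cl2, 0 °C
Reagents that add atoms: methyl chloroformate, COC(=O)Cl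
Why: O-acylation of the primary allylic alcohol with a chloroformate gives the linear carbonate, the usual leaving group for iridium-catalysed allylic substitution.

Step 6
Reactants: 5 4-(benzyloxy)-2-bromo-3,5-dimethoxyphenol; 9 (E)-3-(3,4-dimethoxyphenyl)allyl methyl carbonate
Product: 11 (S)-1-(3,4-dimethoxyphenyl)prop-2-en-1-yl 4-(benzyloxy)-2-bromo-3,5-dimethoxyphenyl ether, via lithium aryloxide 10 (not isolated)
Conditions: 5, LiN(SiMe3)2, THF, 0 °C, volatiles removed; then 9, [Ir(cod)Cl]2 (2 mol %), (Sa,Sc,Sc)-L (4 mol %, pre-activated with n-PrNH2), THF, rt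
Reagents that add atoms: lithium bis(trimethylsilyl)amide, [Li+].C[Si](C)(C)[N-][Si](C)(C)C (lithium of 10 only)
Why: In this iridium-catalysed asymmetric allylic etherification the cyclometalated iridium phosphoramidite ionises the linear carbonate to an η3-allyl complex whose aryl-bearing terminus is attacked by the aryloxide anti to the metal, which should give the branched ether and set the future C2 as (S) under ligand control, a reaction type established for electron-rich cinnamyl carbonates and ortho-substituted aryloxides.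

Step 7
Reactants: 11 (S)-1-(3,4-dimethoxyphenyl)prop-2-en-1-yl 4-(benzyloxy)-2-bromo-3,5-dimethoxyphenyl ether
Product: 13 (S)-3-[4-(benzyloxy)-2-bromo-3,5-dimethoxyphenoxy]-3-(3,4-dimethoxyphenyl)propan-1-ol, via B-alkyl-9-BBN adduct 12 (not isolated)
Conditions: 9-BBN, THF, 0 °C to rt; then aq NaOH, 30% H2O2, 0 °C
Reagents that add atoms: 9-borabicyclo[3.3.1]nonane, B1C2CCCC1CCC2 (boryl group of 12 only); hydrogen peroxide, OO
Why: Hydroboration–oxidation with the bulky 9-BBN places boron on the terminal carbon (anti-Markovnikov), far enough from the ether oxygen that no β-elimination is possible, and the stereocentre takes no part.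

Step 8
Reactants: 13 (S)-3-[4-(benzyloxy)-2-bromo-3,5-dimethoxyphenoxy]-3-(3,4-dimethoxyphenyl)propan-1-ol
Product: 15 (S)-3-[4-(benzyloxy)-2-bromo-3,5-dimethoxyphenoxy]-3-(3,4-dimethoxyphenyl)propanoic acid, via aldehyde 14 (not isolated)
Conditions: TEMPO (20 mol %), PhI(OAc)2 (2.2 equiv), MeCN/H2O 1:1, 0 °C to rt
Reagents that add atoms: water, O
Why: Nitroxyl-catalysed oxidation with PhI(OAc)2 in aqueous acetonitrile takes the primary alcohol through aldehyde 14 and its hydrate to the acid in a weakly acidic, chlorine-free medium, which disfavours both E1cB loss of aryloxide from 14 and halogenation of the electron-rich rings.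

Step 9
Reactants: 15 (S)-3-[4-(benzyloxy)-2-bromo-3,5-dimethoxyphenoxy]-3-(3,4-dimethoxyphenyl)propanoic acid; 16 N,O-dimethylhydroxylamine hydrochloride
Product: 18 (S)-3-[4-(benzyloxy)-2-bromo-3,5-dimethoxyphenoxy]-3-(3,4-dimethoxyphenyl)-N-methoxy-N-methylpropanamide, via acyl imidazolide 17 (not isolated)
Conditions: CDI, CH2Cl2, 0 °C to rt; then 16, rt
Reagents that add atoms: 1,1'-carbonyldiimidazole, O=C(n1ccnc1)n1ccnc1 (imidazolyl group of 17 only)
Why: Carbonyldiimidazole activation followed by aminolysis with the hydrochloride salt gives the Weinreb amide without any added strong base, which should keep β-elimination of the aryloxide, and with it loss of the stereocentre, at bay.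

Step 10
Reactants: 18 (S)-3-[4-(benzyloxy)-2-bromo-3,5-dimethoxyphenoxy]-3-(3,4-dimethoxyphenyl)-N-methoxy-N-methylpropanamide
Product: 21 (S)-6-(benzyloxy)-5,7,3',4'-tetramethoxyflavanone, via aryllithium 19 (not isolated), via lithium hemiaminal alkoxide 20 (not isolated)
Conditions: t-BuLi (2.1 equiv), THF/Et2O/pentane 4:1:1, −100 °C, 15 min; AcOH in THF, −100 to −78 °C; pH 7 buffer
Reagents that add atoms: tert-butyllithium, [Li]C(C)(C)C (lithium of 19 and 20 only)
Why: Bromine–lithium exchange with t-BuLi (the second equivalent destroys the t-BuBr formed) should be faster at −100 °C than any proton transfer and puts the carbanion on C4a, where the flanking C5 methoxy oxygen and O1 stabilise it by induction and lithium coordination. Aryllithium 19 then adds to the tethered Weinreb carbonyl, forming C4–C4a and closing the pyranone ring C in a 6-exo-trig mode, the closest known reaction type being the Parham cyclisation of 3-(2-bromoaryloxy)propanoic acid derivatives to chroman-4-ones. The N-methoxy chelate 20 holds C4 at the tetrahedral stage, so that no ketone, no second addition and no retro-oxa-Michael opening are possible before the cold acidic quench. No lasting stereocentre is created, since the hemiaminal carbon of 20 becomes the planar C4 carbonyl, and C2 from step 6 is a spectator whose bonds are not touched. The selectivity needed is exchange and ring closure over deprotonation at C3 (which would expel the aryloxide) and over attack of t-BuLi on the amide; the bromine fixes the site of metalation, the six-membered transition state makes the acylation fast, and amide α-protons are only weakly acidic. An anionic closure is preferred to an acid-mediated acylation because the C2–O1 bond, benzylic to a dimethoxyphenyl ring, would be prone to ionise under Lewis or Brønsted acid.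

Step 11
Reactants: 21 (S)-6-(benzyloxy)-5,7,3',4'-tetramethoxyflavanone
Product: 22 (S)-6-hydroxy-5,7,3',4'-tetramethoxyflavanone
Conditions: H2 (1 atm), 10% Pd/C, EtOAc, rt, stopped at full conversion
Reagents that add atoms: none
Why: Catalytic hydrogenolysis cleaves the O-benzyl bond under neutral conditions, so that neither base-induced opening to the chalcone nor acid ionisation at C2 can erode the configuration, and under one atmosphere in ethyl acetate the aryl ketone and the cyclic C2–O1 bond of flavanones normally persist.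

**Compound list**

1 | syringaldehyde (4-hydroxy-3,5-dimethoxybenzaldehyde) | COc1cc(C=O)cc(OC)c1O | starting material
2 | 4-(benzyloxy)-3,5-dimethoxybenzaldehyde | COc1cc(C=O)cc(OC)c1OCc1ccccc1 | intermediate
3 | 4-(benzyloxy)-2-bromo-3,5-dimethoxybenzaldehyde | COc1cc(C=O)c(Br)c(OC)c1OCc1ccccc1 | intermediate
4 | 4-(benzyloxy)-2-bromo-3,5-dimethoxyphenyl formate | COc1cc(OC=O)c(Br)c(OC)c1OCc1ccccc1 | intermediate
5 | 4-(benzyloxy)-2-bromo-3,5-dimethoxyphenol | COc1cc(O)c(Br)c(OC)c1OCc1ccccc1 | intermediate
6 | (E)-3,4-dimethoxycinnamic acid | COc1ccc(/C=C/C(=O)O)cc1OC | starting material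
7 | (E)-3,4-dimethoxycinnamic ethyl carbonic anhydride | CCOC(=O)OC(=O)/C=C/c1ccc(OC)c(OC)c1 | intermediate
8 | (E)-3-(3,4-dimethoxyphenyl)prop-2-en-1-ol | COc1ccc(/C=C/CO)cc1OC | intermediate
9 | (E)-3-(3,4-dimethoxyphenyl)allyl methyl carbonate | COC(=O)OC/C=C/c1ccc(OC)c(OC)c1 | intermediate
10 | lithium 4-(benzyloxy)-2-bromo-3,5-dimethoxyphenoxide | COc1cc([O-])c(Br)c(OC)c1OCc1ccccc1.[Li+] | intermediate
11 | (S)-1-(3,4-dimethoxyphenyl)prop-2-en-1-yl 4-(benzyloxy)-2-bromo-3,5-dimethoxyphenyl ether | COc1ccc([C@@H](Oc2cc(OC)c(OCc3ccccc3)c(OC)c2Br)C=C)cc1OC | intermediate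
12 | (S)-9-{3-[4-(benzyloxy)-2-bromo-3,5-dimethoxyphenoxy]-3-(3,4-dimethoxyphenyl)propyl}-9-borabicyclo[3.3.1]nonane | COc1ccc([C@@H](Oc2cc(OC)c(OCc3ccccc3)c(OC)c2Br)CCB2C3CCCC2CCC3)cc1OC | intermediate
13 | (S)-3-[4-(benzyloxy)-2-bromo-3,5-dimethoxyphenoxy]-3-(3,4-dimethoxyphenyl)propan-1-ol | COc1ccc([C@@H](Oc2cc(OC)c(OCc3ccccc3)c(OC)c2Br)CCO)cc1OC | intermediate
14 | (S)-3-[4-(benzyloxy)-2-bromo-3,5-dimethoxyphenoxy]-3-(3,4-dimethoxyphenyl)propanal | COc1ccc([C@@H](Oc2cc(OC)c(OCc3ccccc3)c(OC)c2Br)CC=O)cc1OC | intermediate
15 | (S)-3-[4-(benzyloxy)-2-bromo-3,5-dimethoxyphenoxy]-3-(3,4-dimethoxyphenyl)propanoic acid | COc1ccc([C@@H](Oc2cc(OC)c(OCc3ccccc3)c(OC)c2Br)CC(=O)O)cc1OC | intermediate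
16 | N,O-dimethylhydroxylamine hydrochloride | CNOC.Cl | starting material
17 | (S)-3-[4-(benzyloxy)-2-bromo-3,5-dimethoxyphenoxy]-3-(3,4-dimethoxyphenyl)-1-(1H-imidazol-1-yl)propan-1-one | COc1ccc([C@@H](Oc2cc(OC)c(OCc3ccccc3)c(OC)c2Br)CC(=O)n2ccnc2)cc1OC | intermediate
18 | (S)-3-[4-(benzyloxy)-2-bromo-3,5-dimethoxyphenoxy]-3-(3,4-dimethoxyphenyl)-N-methoxy-N-methylpropanamide | COc1ccc([C@@H](Oc2cc(OC)c(OCc3ccccc3)c(OC)c2Br)CC(=O)N(C)OC)cc1OC | intermediate
19 | aryllithium from 18 (lithium in place of bromine at C4a) | COc1ccc([C@@H](Oc2cc(OC)c(OCc3ccccc3)c(OC)c2[Li])CC(=O)N(C)OC)cc1OC | intermediate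
20 | lithium (2S)-6-(benzyloxy)-2-(3,4-dimethoxyphenyl)-5,7-dimethoxy-4-[methoxy(methyl)amino]chroman-4-olate (C4 configuration undefined, transient) | COc1ccc([C@@H]2CC([O-])(N(C)OC)c3c(cc(OC)c(OCc4ccccc4)c3OC)O2)cc1OC.[Li+] | intermediate
21 | (S)-6-(benzyloxy)-5,7,3',4'-tetramethoxyflavanone | COc1ccc([C@@H]2CC(=O)c3c(cc(OC)c(OCc4ccccc4)c3OC)O2)cc1OC | intermediate
22 | (S)-6-hydroxy-5,7,3',4'-tetramethoxyflavanone, (2S)-2-(3,4-dimethoxyphenyl)-6-hydroxy-5,7-dimethoxy-2,3-dihydro-4H-chromen-4-one | COc1ccc([C@@H]2CC(=O)c3c(cc(OC)c(O)c3OC)O2)cc1OC | target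

Total step count: 11. Longest linear sequence: 9 (steps 1–3 and 6–11); the cinnamyl branch (steps 4 and 5) joins at step 6.

**Steps most likely to fail**

**Step 10.**
- Risk: proton transfer may outrun ring closure. This could mean deprotonation at C3 with expulsion of the aryloxide, quenching of the aryl anion to the debrominated ether, or attack of the alkyllithium on the amide.
- Fallback: it sets out from acid 15 and forms the same C4–C4a bond in the cationic sense at the other, still unsubstituted ortho position, which the symmetry of ring A makes equivalent.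
- Ring closure: treatment of 15 with (CF3CO)2O in CH2Cl2 at 0 °C should give the mixed trifluoroacetic anhydride F1. F1 acylates the ring, which is activated by three oxygen donors, without a Lewis acid (intramolecular Friedel–Crafts acylation) to give (S)-6-(benzyloxy)-8-bromo-5,7,3',4'-tetramethoxyflavanone F2.
- Return: hydrogenation over 10% Pd/C with NaOAc in EtOAc/MeOH then removes the C8 bromine and the benzyl group together, and the sequence comes back to the route at 22.
- Cost: the benzylic ether is exposed to trifluoroacetic acid, so the enantiopurity would have to be checked at F2.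

**Step 6.**
- Risk: branched selectivity or enantiopurity may erode through reversible ionisation of the electron-rich benzylic ether on the catalyst, or the ortho-bromo aryloxide may react sluggishly.
- Fallback: it sets out from phenol 5 and replaces the catalytic C–O bond formation by an SN2 inversion.
- Alcohol partner: purchased 3-chloro-1-(3,4-dimethoxyphenyl)propan-1-one F3 undergoes CBS reduction ((S)-Me-CBS oxazaborolidine, BH3·SMe2, THF, −20 °C) to (R)-3-chloro-1-(3,4-dimethoxyphenyl)propan-1-ol F4.
- Coupling: a Mitsunobu reaction of F4 with 5 (PPh3, DIAD, toluene, 0 °C) should give, with inversion, (S)-3-chloro-1-(3,4-dimethoxyphenyl)propyl 4-(benzyloxy)-2-bromo-3,5-dimethoxyphenyl ether F5. This partner has no acidic α-hydrogen that could divert the reaction into elimination.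
- Return: displacement with CsOAc (NaI cat., DMF, 70 °C) leads to (S)-3-[4-(benzyloxy)-2-bromo-3,5-dimethoxyphenoxy]-3-(3,4-dimethoxyphenyl)propyl acetate F6, and methanolysis (K2CO3, MeOH) comes back to the route at 13.

**Step 9.**
- Risk: the activated acyl compound may lose the aryloxide by β-elimination under the influence of imidazole or the free amine.
- Fallback: it sets out from acid 15, omits the amide and uses the carboxylate itself as the electrophile of the Parham cyclisation. A carboxylate is almost immune to α-deprotonation.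
- Sequence: n-BuLi (2.1 equiv, THF, −100 °C) first gives lithium (S)-3-[4-(benzyloxy)-2-bromo-3,5-dimethoxyphenoxy]-3-(3,4-dimethoxyphenyl)propanoate F7. It then effects the exchange to the aryllithium carboxylate F8, which closes to the dilithium chroman-4,4-diolate F9.
- Return: quenching with AcOH at −78 °C comes back to the route at 21.

**Further compounds**

F1 | step 10 | (S)-3-[4-(benzyloxy)-2-bromo-3,5-dimethoxyphenoxy]-3-(3,4-dimethoxyphenyl)propanoic trifluoroacetic anhydride | COc1ccc([C@@H](Oc2cc(OC)c(OCc3ccccc3)c(OC)c2Br)CC(=O)OC(=O)C(F)(F)F)cc1OC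
F2 | step 10 | (S)-6-(benzyloxy)-8-bromo-5,7,3',4'-tetramethoxyflavanone | COc1ccc([C@@H]2CC(=O)c3c(c(Br)c(OC)c(OCc4ccccc4)c3OC)O2)cc1OC
F3 | step 6 | 3-chloro-1-(3,4-dimethoxyphenyl)propan-1-one (purchased) | COc1ccc(C(=O)CCCl)cc1OC
F4 | step 6 | (R)-3-chloro-1-(3,4-dimethoxyphenyl)propan-1-ol | COc1ccc([C@H](O)CCCl)cc1OC
F5 | step 6 | (S)-3-chloro-1-(3,4-dimethoxyphenyl)propyl 4-(benzyloxy)-2-bromo-3,5-dimethoxyphenyl ether | COc1ccc([C@@H](Oc2cc(OC)c(OCc3ccccc3)c(OC)c2Br)CCCl)cc1OC
F6 | step 6 | (S)-3-[4-(benzyloxy)-2-bromo-3,5-dimethoxyphenoxy]-3-(3,4-dimethoxyphenyl)propyl acetate | COc1ccc([C@@H](Oc2cc(OC)c(OCc3ccccc3)c(OC)c2Br)CCOC(C)=O)cc1OC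
F7 | step 9 | lithium (S)-3-[4-(benzyloxy)-2-bromo-3,5-dimethoxyphenoxy]-3-(3,4-dimethoxyphenyl)propanoate | COc1ccc([C@@H](Oc2cc(OC)c(OCc3ccccc3)c(OC)c2Br)CC(=O)[O-])cc1OC.[Li+]
F8 | step 9 | aryllithium carboxylate from F7 (lithium in place of bromine) | COc1ccc([C@@H](Oc2cc(OC)c(OCc3ccccc3)c(OC)c2[Li])CC(=O)[O-])cc1OC.[Li+]
F9 | step 9 | dilithium (2S)-6-(benzyloxy)-2-(3,4-dimethoxyphenyl)-5,7-dimethoxychroman-4,4-diolate | COc1ccc([C@@H]2CC([O-])([O-])c3c(cc(OC)c(OCc4ccccc4)c3OC)O2)cc1OC.[Li+].[Li+]
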